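The constants used here are those of an exercise; no experiment stands behind them.

**Fixed ledger.** Every turn of the cycle spends one partner and one substrate, so, catalyst-sized amounts aside, the two fall by equal amounts.

| flask | substrate | partner | free catalyst | time |
|---|---|---|---|---|
| oak | 5.0 × 10⁻⁴ M | 0.250 mM | 0.50 µM | 15 s |
| alder | 5.0 × 10⁻⁴ M | 0.500 mM | 0.50 µM | 15 s |

    catalyst intermediate C ⇌ free catalyst + target (K1 = 0.0083 M, k1 = 2100 s⁻¹)
    target + free catalyst ⇌ isomer of the product + free catalyst, rate k2*[free catalyst]*[target] forward; the back reaction follows from the equilibrium constant (K2 = 0.46, k2 = 2.5 × 10⁵ M⁻¹ s⁻¹)
    substrate + catalyst intermediate B → catalyst intermediate C (k3 = 3.5 × 10⁵ M⁻¹ s⁻¹)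
    catalyst intermediate A → by-product + catalyst intermediate B (k4 = 180 s⁻¹)
    partner + free catalyst → catalyst intermediate A (k5 = 8.1 × 10⁷ M⁻¹ s⁻¹)

- which of these there is most of at the end, counted by the substrate in it, oak (target / isomer of the product / catalyst intermediate C / substrate)
- which of these there is most of at the end, counted by the substrate in it, alder (target / isomer of the product / catalyst intermediate C / substrate)
- amount of the one of these that there is most of at the end, in percent of the substrate charged, oak
- amount of the one of these that there is most of at the end, in percent of the substrate charged, alder

**Ledger floor.** In oak the partner is the limiting reagent, 0.250 mM against 5.0 × 10⁻⁴ M of substrate, so the ledger stops substrate at 50.0% of its charge. In alder the two charges are equal, and the ledger's floor is 0%.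

**Cycle budget.** At the start of oak, free catalyst is caught in about 4.94 × 10⁻⁵ s and catalyst intermediate C opens in 4.76 × 10⁻⁴ s. Both are shorter than the 0.00556 s that catalyst intermediate A takes to lose by-product . I therefore take those two steps as instantaneous and let the catalyst rest in intermediates A and B, its resting state. Summing the turns gives a rule: substrate spent divided by 180 s⁻¹, plus the natural logarithm of substrate's fall divided by 3.5 × 10⁵ M⁻¹ s⁻¹, equals the cycle budget, which is catalyst charge times time, 0.00750 mM·s.

**Where they part.** Oak and alder have the same budget. Bringing substrate to 16.7% of its charge costs 99.1% of the budget, so in alder I expect about 16.7% substrate left and 83.3% target. In oak the same budget reaches below the floor, but the rule assumes partner is present, and the partner's charge is spent by 6.74 s, earlier than 15 s. So the budget cheats in oak and the floor stands. The remaining 8.26 s exceeds target's forward half-life of 5.5 s, so I split oak's product by 0.46: 34.2% target and 15.8% isomer of the product. Substrate then leads in oak.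

**The forecast.** It says substrate at 50% for oak and target at 82% for alder, slightly below my alder figure. Of alder it argues that “free catalyst stays scarce, so almost no isomerisation occurs”.

**The flasks.** Oak ends with substrate at 50.0%, and alder with target at 82.3%. Alder's substrate reading of 17.5% costs 97.1% of the budget. A flask like oak but charged with 2.0 × 10⁻⁴ M of substrate has 1.25 equiv of partner, so the ledger sets no floor there, and its budget is unchanged. Bringing substrate to 10.0% of its charge costs 101% of that budget, so I expect substrate to stop near that figure. That flask holds 10.6% substrate and 89.2% target.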